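Ring A, the phenol ring, is assembled by benzannulation, not by substitution of a benzene. The disconnection cuts its C1–C2 and C3–C4 bonds: C1 (with its oxygen) and C4–C6 come from 3-acetoxy-2-pyrone, while C2 (aryloxy) and C3 (bromine) are the two carbons of 2-bromophenyl bromoethynyl ether. One thermal operation, [4+2] cycloaddition then loss of CO2, closes ring A with the contiguous C1–O/C2–OAr/C3–Br triad already in place, which is the feature exploited. The precursors are the acetylated hydroxypyrone and a bromo ynol ether made from 2-bromophenol through its formate and dibromovinyl ether. Acetate methanolysis and dibromination at C4 and C6 finish the synthesis.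

Key step: step 5

Remark: the target has no stereocentre and its diaryl ether axis is not configurationally stable, so it is achiral and no enantiocontrol is needed. Ring A is numbered C1 (OH), C2 (OAr), C3–C6; the 2-bromophenyl ring is ring B.

Step 1
Reactants: 1 3-hydroxy-2H-pyran-2-one
Product: 2 2-oxo-2H-pyran-3-yl acetate (3-acetoxy-2H-pyran-2-one)
Conditions: Ac2O, pyridine, CH2Cl2, 0 °C → rt
Reagents that add atoms: acetic anhydride, CC(=O)OC(C)=O
Why: O-acylation of the acidic enolic hydroxyl is a routine esterification and turns the electron-rich hydroxy diene into a neutral acyloxy pyrone suited to an electron-rich alkyne.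

Step 2
Reactants: 3 2-bromophenol
Product: 4 2-bromophenyl formate
Conditions: HCO2H, Ac2O, 60 °C; then 3, NaOAc (cat.), PhMe, 0 °C → rt
Reagents that add atoms: acetic formic anhydride, CC(=O)OC=O (made in the flask from formic acid, OC=O, and acetic anhydride, CC(=O)OC(C)=O)
Why: O-formylation with the mixed anhydride, which transfers its more electrophilic formyl group to the phenol, is the usual way to aryl formates.

Step 3
Reactants: 4 2-bromophenyl formate; 5 carbon tetrabromide
Product: 6 1-bromo-2-[(2,2-dibromoethenyl)oxy]benzene
Conditions: 5 (2 equiv), PPh3 (4 equiv), CH2Cl2, 0 °C; then 4, 0 °C → rt; chromatography on Et3N-deactivated silica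
Reagents that add atoms: none
Why: Ramirez dibromo-olefination (first stage of the Corey–Fuchs sequence), in which Ph3P=CBr2 undergoes a Wittig reaction at the aldehyde-like formate carbonyl as established for formate esters, while the aryl bromide is inert.

Step 4
Reactants: 6 1-bromo-2-[(2,2-dibromoethenyl)oxy]benzene
Product: 7 1-bromo-2-[(bromoethynyl)oxy]benzene
Conditions: LiHMDS (1.1 equiv), THF, −78 °C; pH 7 buffer quench, cold work-up, used at once
Reagents that add atoms: none
Why: Base-induced anti-dehydrobromination (E2) of a 1,1-dibromoalkene to the 1-bromoalkyne should be easy because the vinyl hydrogen always has a trans bromine, and the hindered amide at −78 °C should neither exchange the aryl bromide nor add to the ynol ether.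

Step 5
Reactants: 2 2-oxo-2H-pyran-3-yl acetate; 7 1-bromo-2-[(bromoethynyl)oxy]benzene
Product: 9 3-bromo-2-(2-bromophenoxy)phenyl acetate, via bicyclic lactone cycloadduct 8 (not isolated)
Conditions: 2 (2 equiv), PhMe, BHT (cat.), sealed tube, 120 °C
Reagents that add atoms: none
Why: Proposed new method: the polarised alkyne should add across C3 and C6 of the pyrone in an asynchronous inverse-electron-demand [4+2] cycloaddition, its bromine-bearing carbon (β to oxygen, the nucleophilic end of an ynol ether) bonding to the electrophilic C6 and its oxygen-bearing carbon to C3, to give bridged lactone 8, which at this temperature should lose CO2 by retro-[4+2] and aromatise. The closest known reaction type is the Diels–Alder/decarboxylation benzannulation of 2-pyrones, including 3-heteroatom-substituted ones, with alkynes such as ynamines and alkynyl ethers; a 1-bromoalkynyl aryl ether has not been used as the 2π partner. Ring A is closed as a six-membered carbocycle by intermolecular [4+2] cycloaddition, forming its C1–C2 and C3–C4 bonds, and becomes benzenoid by retro-Diels–Alder extrusion of the CO2 bridge. No stereocentre remains, since the two bridgehead centres of racemic 8 are destroyed on aromatisation. The step needs regioselectivity only, and the matched polarity (aryloxy donor on the alkyne, lactone carbonyl acceptor on the diene) should place the aryloxy carbon next to the acetoxy carbon; the aryl ynol ether has no hydrogen placed for retro-ene loss to a ketene, so it should tolerate the heating.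

Step 6
Reactants: 9 3-bromo-2-(2-bromophenoxy)phenyl acetate
Product: 10 3-bromo-2-(2-bromophenoxy)phenol
Conditions: K2CO3 (0.2 equiv), MeOH, 0 °C → rt; then 1 M HCl
Reagents that add atoms: none
Why: Base-catalysed transesterification (Zemplén-type methanolysis) should cleave the aryl acetate to the phenol and methyl acetate while the diaryl ether and aryl bromides stay untouched.

Step 7
Reactants: 10 3-bromo-2-(2-bromophenoxy)phenol
Product: 12 3,4,6-tribromo-2-(2-bromophenoxy)phenol, via 3,4-dibromo-2-(2-bromophenoxy)phenol 11 (not isolated)
Conditions: Br2 (2.05 equiv, slow addition), CH2Cl2, 0 °C → rt; aq. Na2S2O3 quench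
Reagents that add atoms: bromine, BrBr
Why: Electrophilic aromatic bromination of the free phenol should take the only open para (C4) and ortho (C6) carbons, since the other ortho carbon carries the aryloxy group, C5 is meta to the hydroxyl, and ring B is a bromine-deactivated diaryl ether ring that should react far more slowly.

Compound list
1 | 3-hydroxy-2H-pyran-2-one | OC1=CC=COC1=O | starting material
2 | 2-oxo-2H-pyran-3-yl acetate (3-acetoxy-2H-pyran-2-one) | CC(=O)OC1=CC=COC1=O | intermediate
3 | 2-bromophenol | Oc1ccccc1Br | starting material
4 | 2-bromophenyl formate | O=COc1ccccc1Br | intermediate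
5 | carbon tetrabromide | BrC(Br)(Br)Br | starting material
6 | 1-bromo-2-[(2,2-dibromoethenyl)oxy]benzene | BrC(Br)=COc1ccccc1Br | intermediate
7 | 1-bromo-2-[(bromoethynyl)oxy]benzene | BrC#COc1ccccc1Br | intermediate
8 | 6-bromo-5-(2-bromophenoxy)-3-oxo-2-oxabicyclo[2.2.2]octa-5,7-dien-4-yl acetate (racemic, not isolated) | CC(=O)OC12C=CC(OC1=O)C(Br)=C2Oc1ccccc1Br | intermediate
9 | 3-bromo-2-(2-bromophenoxy)phenyl acetate | CC(=O)Oc1cccc(Br)c1Oc1ccccc1Br | intermediate
10 | 3-bromo-2-(2-bromophenoxy)phenol | Oc1cccc(Br)c1Oc1ccccc1Br | intermediate
11 | 3,4-dibromo-2-(2-bromophenoxy)phenol (not isolated) | Oc1ccc(Br)c(Br)c1Oc1ccccc1Br | intermediate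
12 | 3,4,6-tribromo-2-(2-bromophenoxy)phenol | Oc1c(Br)cc(Br)c(Br)c1Oc1ccccc1Br | target

Total step count: 7. Longest linear sequence: 6 steps (steps 2–7, from 2-bromophenol).

Steps most likely to fail

Step 5 (Proposed new method). Thermal self-reaction of the bromo ynol ether may outpace a sluggish cycloaddition, or the partners may combine in the reverse orientation. The fallback uses known chemistry and sets out from 2-bromophenol 3. Nucleophilic aromatic substitution of commercial 3-bromo-2-fluorobenzaldehyde (O=Cc1cccc(Br)c1F) by 3 (K2CO3, DMAc, 100 °C) should give 3-bromo-2-(2-bromophenoxy)benzaldehyde F1. Baeyer–Villiger oxidation (mCPBA, CH2Cl2, rt), with migration of the oxygen-substituted aryl group, should give 3-bromo-2-(2-bromophenoxy)phenyl formate F2. Methanolysis (K2CO3, MeOH) then returns to the route at phenol 10.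

Step 4. The bromoalkynyl ether may be destroyed as it forms, by addition of the amide base or by oligomerisation and hydration during work-up and concentration. The fallback makes the bromoalkyne under neutral conditions and sets out from 2-bromophenol 3. Iridium-catalysed transfer vinylation (vinyl acetate, [Ir(cod)Cl]2 cat., Na2CO3, PhMe, 100 °C) should give 1-bromo-2-(ethenyloxy)benzene F3. Addition of Br2 (CH2Cl2, −78 °C) should give racemic 1-bromo-2-(1,2-dibromoethoxy)benzene F4. Warming with N,N-diethylaniline should remove one HBr to give mainly 1-bromo-2-{[(Z)-2-bromoethenyl]oxy}benzene F5. Anti-elimination with KOtBu (THF, 0 °C), the classical phenoxyacetylene sequence, should give 1-bromo-2-(ethynyloxy)benzene F6. Bromination of the terminal alkyne (NBS, AgNO3 cat., acetone, rt) comes back to the route at 7.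

Step 3. Acyl transfer from the activated aryl formate to the ylide, with loss of the 2-bromophenoxide, may outrun oxaphosphetane formation. The fallback avoids the formate and sets out from 2-bromophenol 3. Treatment with tribromoethylene (BrC=C(Br)Br; K2CO3, DMF, 70 °C, under inert gas) should give 1-bromo-2-{[(E)-1,2-dibromoethenyl]oxy}benzene F7 by anti-addition of the phenoxide to dibromoacetylene formed and consumed in solution. This is the bromine analogue of the established trichloroethylene route to aryl 1,2-dichlorovinyl ethers. LiHMDS (THF, −78 → −20 °C) should then deprotonate the vinyl C–H and expel the bromide on the oxygen-bearing carbon, returning to the route at 7.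

Further compounds
F1 | step 5 | 3-bromo-2-(2-bromophenoxy)benzaldehyde | O=Cc1cccc(Br)c1Oc1ccccc1Br
F2 | step 5 | 3-bromo-2-(2-bromophenoxy)phenyl formate | O=COc1cccc(Br)c1Oc1ccccc1Br
F3 | step 4 | 1-bromo-2-(ethenyloxy)benzene | C=COc1ccccc1Br
F4 | step 4 | 1-bromo-2-(1,2-dibromoethoxy)benzene (racemic) | BrCC(Br)Oc1ccccc1Br
F5 | step 4 | 1-bromo-2-{[(Z)-2-bromoethenyl]oxy}benzene | Br/C=C\Oc1ccccc1Br
F6 | step 4 | 1-bromo-2-(ethynyloxy)benzene | C#COc1ccccc1Br
F7 | step 3 | 1-bromo-2-{[(E)-1,2-dibromoethenyl]oxy}benzene | Br/C=C(/Br)Oc1ccccc1Br
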